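The C17 side chain plus one carboxyl carbon is a C18 hydroxy-dienoic (oxylipin-type) acid. Everything therefore rests on cutting the bond between benzylic C1′ and ring carbon C5, the only position of the resorcinol ring meta to both oxygens and thus closed to Friedel–Crafts chemistry. In one flask the free (9Z,13S,15Z)-13-hydroxyoctadeca-9,15-dienoic acid is activated as its N-hydroxyphthalimide ester. It is then coupled electroreductively, under nickel catalysis with loss of CO2, with bis-silylated 5-iodoresorcinol. Two electrophilic carbons are united through a primary C1′ radical, leaving hydroxyl, stereocentre and both Z-alkenes untouched. The acid arises in three steps from an L-glutamic-acid-derived lactone tosylate.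

Key step: step 6

Remark: the carbinol carbon is read from the SMILES as (S). It is C12′ of the side chain and C13 of the acid. Primed numbers count side-chain carbons from the ring.

Step 1
Reactants: 1 EtLi (ethyllithium); 2 CuBr·SMe2; 3 acetylene; 4 (S)-(5-oxotetrahydrofuran-2-yl)methyl 4-methylbenzenesulfonate
Product: 7 (S)-5-[(Z)-pent-2-en-1-yl]dihydrofuran-2(3H)-one, via Et2CuLi 5 (not isolated), via [(Z)-EtCH=CH]2CuLi 6 (not isolated)
Conditions: EtLi (4 equiv), CuBr·SMe2 (2 equiv), Et2O, −40 °C; HC≡CH (4 equiv), −50 → −25 °C; then 4 (1 equiv), THF, −30 → 0 °C; aq. NH4Cl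
Reagents that add atoms: none
Why: Syn-carbocupration of acetylene (Normant-type) by 5 should give the (Z)-alkenyl cuprate 6, whose SN2 displacement of the primary tosylate (cuprate–sulfonate coupling) retains the alkene geometry, spares the lactone carbonyl and leaves the C–O bond of the stereocentre intact, so the (S) centre of 4 becomes C12′ and C14′=C15′ is set as Z.

Step 2
Reactants: 7 (S)-5-[(Z)-pent-2-en-1-yl]dihydrofuran-2(3H)-one
Product: 8 (5S)-5-[(Z)-pent-2-en-1-yl]tetrahydrofuran-2-ol (lactol, mixture of anomers)
Conditions: i-Bu2AlH (1.1 equiv), CH2Cl2, −78 °C; aq. potassium sodium tartrate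
Reagents that add atoms: none
Why: Partial lactone reduction with i-Bu2AlH stops at the aluminium hemiacetal at −78 °C, the isolated alkene is inert, and the new anomeric centre may form unselectively because step 4 erases it.

Step 3
Reactants: 9 9-bromononanoic acid
Product: 10 (8-carboxyoctyl)triphenylphosphonium bromide
Conditions: PPh3 (1.05 equiv), MeCN, reflux
Reagents that add atoms: triphenylphosphine, c1ccc(cc1)P(c1ccccc1)c1ccccc1
Why: SN2 quaternisation of the phosphine by the primary bromide (phosphonium salt formation) tolerates the free carboxylic acid.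

Step 4
Reactants: 8 (5S)-5-[(Z)-pent-2-en-1-yl]tetrahydrofuran-2-ol; 10 (8-carboxyoctyl)triphenylphosphonium bromide
Product: 12 (9Z,13S,15Z)-13-hydroxyoctadeca-9,15-dienoic acid, via sodium 9-(triphenylphosphoranylidene)nonanoate 11 (not isolated)
Conditions: 10 (2.5 equiv), NaN(SiMe3)2 (5 equiv), THF, 0 °C; then 8, −78 °C → rt; 1 M HCl to pH 4
Reagents that add atoms: none
Why: Wittig olefination of the open hydroxy-aldehyde form of the lactol with a non-stabilised, lithium-free ylide runs under kinetic control through the cis-oxaphosphetane and should set C9=C10 (later C8′=C9′) as Z; this lactol/carboxy-ylide pairing is standard in prostanoid chemistry and does not involve the carbinol centre.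

Step 5
Reactants: 13 5-iodobenzene-1,3-diol
Product: 14 1-iodo-3,5-bis(triisopropylsilyloxy)benzene
Conditions: i-Pr3SiCl (2.4 equiv), imidazole (5 equiv), DMF, rt
Reagents that add atoms: triisopropylsilyl chloride, CC(C)[Si](Cl)(C(C)C)C(C)C
Why: Imidazole-promoted O-silylation masks both phenols, which would otherwise be acylated by the active ester or discharged at the cathode in step 6, as base-robust silyl ethers.

Step 6
Reactants: 12 (9Z,13S,15Z)-13-hydroxyoctadeca-9,15-dienoic acid; 14 1-iodo-3,5-bis(triisopropylsilyloxy)benzene; 15 N-hydroxyphthalimide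
Product: 17 (3Z,6S,9Z)-17-[3,5-bis(triisopropylsilyloxy)phenyl]heptadeca-3,9-dien-6-ol, via N-acyloxyphthalimide 16 (not isolated)
Conditions: 12, 15 (1.05 equiv), DIC (1.05 equiv), dry DMF, rt, 2 h; then 14 (1.5 equiv), NiCl2·6H2O (20 mol %), 2,2′-bipyridine (20 mol %), AgNO3 (0.3 equiv), undivided cell, Mg anode, reticulated vitreous carbon cathode, constant current, ca. 3 F/mol, rt; 0.5 M HCl work-up
Reagents that add atoms: none
Why: DIC condenses the carboxyl group of 12 with 15 chemoselectively, because without an acyl-transfer catalyst the acidic N–OH outcompetes the secondary alcohol, and this gives 16. At the cathode, coated in situ with silver nanoparticles, divalent nickel–bipyridine is reduced to low-valent nickel, which inserts into the C5–I bond of 14; single-electron reduction of 16 expels phthalimide anion and CO2 to leave the primary C1′ radical, the arylnickel species captures it, and reductive elimination from trivalent nickel forges the C1′–C5 bond while the Mg anode supplies the electrons. The closest known reaction type is the nickel-electrocatalytic decarboxylative arylation of primary alkyl N-hydroxyphthalimide esters, isolated or made in situ, with aryl iodides, which is a reductive cross-electrophile coupling. No ring is closed and no stereocentre is created, and C12′ lies eleven bonds from the radical site. The step needs cross- over homo-coupling, which is secured by the different activation modes of the two electrophiles (two-electron oxidative addition at the sp2 C–I carbon, which is meta to both silyloxy groups and so not deactivated by resonance donation, against one-electron fragmentation of the ester) and by the excess of 14. It also needs the radical to ignore the C8′=C9′ and C14′=C15′ alkenes, which their distance secures because only eight-membered or larger cyclisation modes exist, so both Z geometries should persist.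

Step 7
Reactants: 17 (3Z,6S,9Z)-17-[3,5-bis(triisopropylsilyloxy)phenyl]heptadeca-3,9-dien-6-ol
Product: 18 5-[(8Z,12S,14Z)-12-hydroxyheptadeca-8,14-dien-1-yl]benzene-1,3-diol (target)
Conditions: Bu4NF (2.5 equiv), AcOH (2.5 equiv), THF, 0 °C → rt
Reagents that add atoms: none
Why: Fluoride-induced desilylation of aryl silyl ethers, driven by Si–F bond formation and the phenoxide leaving group and buffered with AcOH, frees both phenols without touching the alcohol, the stereocentre or the Z-alkenes.

Compound list
1 | EtLi (ethyllithium) | [Li]CC | starting material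
2 | CuBr·SMe2 | CSC.Br[Cu] | starting material
3 | acetylene | C#C | starting material
4 | (S)-(5-oxotetrahydrofuran-2-yl)methyl 4-methylbenzenesulfonate | Cc1ccc(cc1)S(=O)(=O)OC[C@@H]1CCC(=O)O1 | starting material
5 | Et2CuLi (lithium diethylcuprate) | [Li+].CC[Cu-]CC | intermediate
6 | [(Z)-EtCH=CH]2CuLi (lithium bis[(Z)-but-1-enyl]cuprate) | [Li+].CC/C=C\[Cu-]/C=C\CC | intermediate
7 | (S)-5-[(Z)-pent-2-en-1-yl]dihydrofuran-2(3H)-one | CC/C=C\C[C@@H]1CCC(=O)O1 | intermediate
8 | (5S)-5-[(Z)-pent-2-en-1-yl]tetrahydrofuran-2-ol (anomeric mixture) | CC/C=C\C[C@@H]1CCC(O)O1 | intermediate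
9 | 9-bromononanoic acid | OC(=O)CCCCCCCCBr | starting material
10 | (8-carboxyoctyl)triphenylphosphonium bromide | OC(=O)CCCCCCCC[P+](c1ccccc1)(c1ccccc1)c1ccccc1.[Br-] | intermediate
11 | sodium 9-(triphenylphosphoranylidene)nonanoate | [Na+].[O-]C(=O)CCCCCCCC=P(c1ccccc1)(c1ccccc1)c1ccccc1 | intermediate
12 | (9Z,13S,15Z)-13-hydroxyoctadeca-9,15-dienoic acid | CC/C=C\C[C@@H](O)CC/C=C\CCCCCCCC(=O)O | intermediate
13 | 5-iodobenzene-1,3-diol | Oc1cc(O)cc(I)c1 | starting material
14 | 1-iodo-3,5-bis(triisopropylsilyloxy)benzene | CC(C)[Si](Oc1cc(I)cc(O[Si](C(C)C)(C(C)C)C(C)C)c1)(C(C)C)C(C)C | intermediate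
15 | N-hydroxyphthalimide | ON1C(=O)c2ccccc2C1=O | starting material
16 | 1,3-dioxoisoindolin-2-yl (9Z,13S,15Z)-13-hydroxyoctadeca-9,15-dienoate | CC/C=C\C[C@@H](O)CC/C=C\CCCCCCCC(=O)ON1C(=O)c2ccccc2C1=O | intermediate
17 | (3Z,6S,9Z)-17-[3,5-bis(triisopropylsilyloxy)phenyl]heptadeca-3,9-dien-6-ol | CC/C=C\C[C@@H](O)CC/C=C\CCCCCCCc1cc(O[Si](C(C)C)(C(C)C)C(C)C)cc(O[Si](C(C)C)(C(C)C)C(C)C)c1 | intermediate
18 | 5-[(8Z,12S,14Z)-12-hydroxyheptadeca-8,14-dien-1-yl]benzene-1,3-diol | CC/C=C\C[C@@H](O)CC/C=C\CCCCCCCc1cc(O)cc(O)c1 | target

Total step count: 7.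
Longest linear sequence: 5 steps (1 → 2 → 4 → 6 → 7).

Steps most likely to fail

Step 6. The primary radical may be lost to hydrogen abstraction or dimerisation before nickel captures it. The aryl iodide may homocouple, or the active ester may slowly acylate the free hydroxyl. The fallback forms the same C1′–C5 bond by a two-electron B-alkyl Suzuki–Miyaura coupling; it sets out from lactol 8 and returns at 17. 8-Bromooct-1-ene and PPh3 give (oct-7-en-1-yl)triphenylphosphonium bromide F1. NaN(SiMe3)2 converts it into (oct-7-en-1-ylidene)triphenylphosphorane F2, which olefinates 8 to (3Z,6S,9Z)-heptadeca-3,9,16-trien-6-ol F3. 9-BBN-H (2.2 equiv) masks the hydroxyl as its borinate and hydroborates only the monosubstituted terminal alkene, giving the O,C-bis(9-borabicyclo[3.3.1]nonan-9-yl) adduct F4. Coupling of F4 with 14 under PdCl2(dppf) and aq. K3PO4 in THF/DMF should give 17.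

Step 1. Displacement of the β-oxygenated primary tosylate may be so slow that the alkenyl cuprate decomposes thermally or loses its geometry. The fallback replaces the cuprate by epoxide alkynylation and semihydrogenation; it sets out from tosylate 4 and returns at 7. NaOMe in MeOH opens the lactone, and the liberated alkoxide closes onto the tosylate to give methyl (S)-3-(oxiran-2-yl)propanoate F5. But-1-yne, n-BuLi and BF3·OEt2 in THF at −78 °C (Yamaguchi–Hirao alkynylation) open the epoxide at its terminal carbon to give methyl (S)-4-hydroxynon-6-ynoate F6. Catalytic TsOH lactonises this to (S)-5-(pent-2-yn-1-yl)dihydrofuran-2(3H)-one F7. H2 over Pd/CaCO3 poisoned with Pb(OAc)2, with quinoline, should then give 7.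

Step 4. Stereochemical drift of the oxaphosphetane in the presence of alkoxide and carboxylate salts may erode the Z selectivity, and the lactol may open only sluggishly. The fallback sets the geometry by alkyne semireduction; it sets out from lactol 8 and returns at 12. Seyferth–Gilbert homologation with dimethyl (1-diazo-2-oxopropyl)phosphonate and K2CO3 in MeOH gives (5S,7Z)-dec-7-en-1-yn-5-ol F8. Its dilithio derivative (n-BuLi, THF/DMPU) is alkylated at the acetylide carbon with lithium 8-bromooctanoate to give (13S,15Z)-13-hydroxyoctadec-15-en-9-ynoic acid F9. Semihydrogenation with H2 over Pd/CaCO3 poisoned with Pb(OAc)2, with quinoline, should give 12.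

Further compounds
F1 | step 6 | (oct-7-en-1-yl)triphenylphosphonium bromide | C=CCCCCCC[P+](c1ccccc1)(c1ccccc1)c1ccccc1.[Br-]
F2 | step 6 | (oct-7-en-1-ylidene)triphenylphosphorane | C=CCCCCCC=P(c1ccccc1)(c1ccccc1)c1ccccc1
F3 | step 6 | (3Z,6S,9Z)-heptadeca-3,9,16-trien-6-ol | CC/C=C\C[C@@H](O)CC/C=C\CCCCCC=C
F4 | step 6 | O,C-bis(9-borabicyclo[3.3.1]nonan-9-yl) adduct of F3 (boron on O at C6 and on C17) | CC/C=C\C[C@@H](OB1C2CCCC1CCC2)CC/C=C\CCCCCCCB1C2CCCC1CCC2
F5 | step 1 | methyl (S)-3-(oxiran-2-yl)propanoate | COC(=O)CC[C@H]1CO1
F6 | step 1 | methyl (S)-4-hydroxynon-6-ynoate | CCC#CC[C@@H](O)CCC(=O)OC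
F7 | step 1 | (S)-5-(pent-2-yn-1-yl)dihydrofuran-2(3H)-one | CCC#CC[C@@H]1CCC(=O)O1
F8 | step 4 | (5S,7Z)-dec-7-en-1-yn-5-ol | CC/C=C\C[C@@H](O)CCC#C
F9 | step 4 | (13S,15Z)-13-hydroxyoctadec-15-en-9-ynoic acid | CC/C=C\C[C@@H](O)CCC#CCCCCCCCC(=O)O
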